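Start with an easy step: multiply the last zeta reading by the charge. At 5.00 h, 31.6% of 0.13 M of L is 41.1 mM of J, made with 2 mM of Q. That is 20.5 J per Q, on a scale whose zero mark is one J per Q, the case in which each Q merely took up a single L.

| flask | L | Q | temperature | remark | time |
|---|---|---|---|---|---|
| zeta | 0.13 M (fed, over 6.0 h) | 2 mM | 110 °C | run made earlier; the fed solution adds 0.10 times the starting volume |  |
| winter | 0.20 M (fed, over 6.0 h) | 1.0 mM | 110 °C | the fed solution adds 0.10 times the starting volume | 25 h |
| midnight | 0.20 M (fed, over 6.0 h) | 8.0 mM | 110 °C | the fed solution adds 0.10 times the starting volume | 25 h |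
| summer | 0.20 M (fed, over 6.0 h) | 1.2 mM | 110 °C | the fed solution adds 0.10 times the starting volume | 25 h |
| dawn | 0.20 M (fed, over 6.0 h) | 4.0 mM | 110 °C | the fed solution adds 0.10 times the starting volume | 25 h |
| dusk | 0.20 M (fed, over 6.0 h) | 2.0 mM | 110 °C | the fed solution adds 0.10 times the starting volume | 25 h |
| spring | 0.20 M (fed, over 6.0 h) | 3.0 mM | 110 °C | the fed solution adds 0.10 times the starting volume | 25 h |

zeta run (percent of the L charged)

| time / h | J / % |
|---|---|
| 0.667 | 0.6 |
| 1.33 | 2.6 |
| 2.00 | 5.6 |
| 3.00 | 13.3 |
| 4.00 | 24.0 |
| 5.00 | 31.6 |

(each reading ± 0.5 percentage points)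

- charges are per starting volume, the dose included; the dosed solution carries all of it
- the earlier runs were read with a standard deviation of 0.5 percentage points
- percentages count the whole charge, also what has not yet gone in
- no earlier run changes the charge of Q; that part of a forecast is a guess

- all flasks from highest to lowest amount of J, in percent of the L charged, at 25 h (winter / midnight / summer / dawn / dusk / spring)
- the same order at 4.0 d (winter / midnight / summer / dawn / dusk / spring)
- the amount of J, in percent of the L charged of the flask you put first, at 25 h
- the amount of J, in percent of the L charged of the flask you put last, at 25 h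

Two views of this flask are in dispute. The first reads zeta as a first-order loss of L with a fading constant, so that [Q] sets a rate and the percent of L follows from it. The second, which is mine, counts instead. In zeta the hourly gain of J fell from 11 percentage points to 7.6 points while L was still going in, a ratio of 0.710. If later hours keep that ratio, zeta ends at 50.2%. This gives the final count of J per Q, the kinetic chain length, 32.7. It is a reading, with the scatter of its readings, and that it holds when [Q] or [L] changes is a guess.

My rule is [J] at the end = count × [Q], up to the charge of L. Winter then gets 16.3%, dusk 32.7%, and midnight reaches the charge, 100%. The rule has no time in it, so it gives the same order at both times.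

The forecast gives midnight > dawn > spring > dusk > summer > winter at 25 h and midnight > dawn > spring > dusk > summer > winter at 4.0 d, with midnight at 77% (60% to 93%) and winter at 43% (28% to 60%). Its ground is: “I assume rate ∝ √Q, which is a guess because no run varied Q”. So the two views share the order and part on the spread. The thing to watch is whether J stops while L still stands.

The flask gives midnight > dawn > spring > dusk > summer > winter at 25 h and midnight > dawn > spring > dusk > summer > winter at 4.0 d, with midnight at 97.8% and winter at 21.9%.

    L + Q → D + J (k = 0.679 M⁻¹ min⁻¹, Ea = 94.0 kJ mol⁻¹)
    L + D → J + D, rate k2*[D]*[L] (k = 2.81 M⁻¹ min⁻¹, Ea = 72.0 kJ mol⁻¹)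
    D + L → E (k = 0.0658 M⁻¹ min⁻¹, Ea = 73.0 kJ mol⁻¹)
    (constants at 110 °C)

Winter, dusk and spring give 43.7, 43.7 and 43.6 J per Q, against my 32.7. Winter stops with 78% of its L left because D + L → E ends the chains: without that step winter gives 96.4%. Both steps of D carry [L], so at 110 °C the ratio of their rates, 42.7, does not depend on [L]. The forecast's view has its place between dusk and midnight: its 54 for 2.0 mM of Q stands above dusk's 43.7%, and its 77% stands below midnight's 97.8%.

Take winter with 0.34 M of L: the count of 32.7 gives 9.60% of that charge. The computed flask gives 12.9% of its L, which is 43.7 J per Q.

The numbers in the tables are simulated with made-up constants; the scatter is artificial.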